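**Retrosynthetic overview**
1. Target ⇒ (desilylation, C7 carbamoylation) ⇒ macrolactam 21 ⇒ aryl C–N disconnection: intramolecular Cu-catalysed N-arylation of a primary enamide by the aryl bromide in seco-amide 20.
2. 20 ⇒ C1–C3 by hydroformylation/Wittig on the C4=C5 vinyl group of 15; C6/C7 by (Z)-γ-methoxyallylboration of enal 13; C8=C9 by cross-metathesis of 10 with methacrolein.
3. 10 ⇒ (Z)-crotylboration of α-methoxy lactol 8 (sets C10, C11).
4. 8 ⇒ C12–OMe by anodic dimethoxylation of cyclic enol ether 6 (new C–O step) ⇒ hydroformylation/dehydration of 4 ⇒ Brown crotylation of aldehyde 2 (sets C14, C15).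
5. Rings: temporary C11–C15 pyran (steps 3–4, opened in step 5), temporary C3–C7 lactol (inside step 10), then the 19-membered lactam (step 11).

Assumption: carbon numbers follow ansamycin numbering (C1 amide carbonyl, C15 benzylic carbinol, C20 aryl carbon bearing Br/N); Ar = 3-bromo-5-[(triisopropylsilyl)oxy]phenyl; carbon-fragment donors are numbered as starting materials, while silylating agents, CO, methanol, water and the isocyanate are listed as reagents.

**Step 1**
Reactants: 1 3-bromo-5-hydroxybenzaldehyde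
Product: 2 3-bromo-5-[(triisopropylsilyl)oxy]benzaldehyde
Conditions: TIPSCl, imidazole, DMF, rt
Reagents that add atoms: triisopropylsilyl chloride CC(C)[Si](Cl)(C(C)C)C(C)C
Why: Imidazole-promoted O-silylation (silyl ether protection) masks the only acidic OH as a TIPS ether that survives the borane, Rh, electrolysis and Cu/K2CO3 steps; no stereocentre is formed.

**Step 2**
Reactants: 2 3-bromo-5-[(triisopropylsilyl)oxy]benzaldehyde; 3 cis-2-butene
Product: 4 (1R,2S)-1-Ar-2-methylbut-3-en-1-ol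
Conditions: 3, n-BuLi, KOt-Bu, THF, −78 to −45 °C; (+)-Ipc2BOMe [from (−)-α-pinene]; BF3·OEt2; 2, −78 °C; NaBO3·4H2O, THF/H2O
Reagents that add atoms: none
Why: Brown asymmetric crotylboration: the (Z)-crotylborane reacts through a closed chair transition state, so Z geometry gives the 14,15-syn pair, and the (−)-α-pinene-derived Ipc ligands direct attack to the Re face of the aldehyde, which sets 15R and 14S.

**Step 3**
Reactants: 4 (1R,2S)-1-Ar-2-methylbut-3-en-1-ol
Product: 6 (2R,3S)-2-Ar-3-methyl-3,4-dihydro-2H-pyran, via lactol 5 (not isolated)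
Conditions: Rh(acac)(CO)2 (1 mol %), Xantphos, CO/H2 (1:1, 10 bar), toluene, 65 °C; then MsCl, Et3N, 0 to 60 °C
Reagents that add atoms: carbon monoxide [C-]#[O+]
Why: Rh/Xantphos hydroformylation is linear-selective on the 3-branched terminal alkene (adds C11), the δ-hydroxy aldehyde closes to lactol 5, and its anomeric mesylate eliminates under Et3N (lactol dehydration) to the cyclic enol ether without touching C14 or C15.

**Step 4**
Reactants: 6 (2R,3S)-2-Ar-3-methyl-3,4-dihydro-2H-pyran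
Product: 8 (3S,5S,6R)-6-Ar-3-methoxy-5-methyltetrahydro-2H-pyran-2-ol (anomer mixture), via dimethoxy acetal 7 (not isolated)
Conditions: RVC anode, Pt cathode, undivided cell, MeOH, Et4NOTs, 2,6-lutidine, constant current (2.2 F/mol), 0 °C; then 1 M HCl, THF, 40 °C
Reagents that add atoms: methanol CO; water O
Why: Proposed new method: anodic oxidation takes one electron from the enol ether (the most easily oxidised group present, well below the bromo-silyloxy arene), methanol adds to C12 of the radical cation on the ring face opposite the pseudo-axial C14 methyl (the other face would create a 1,3-diaxial OMe/Me contact), the α-oxy radical is oxidised to the C11 oxocarbenium ion and trapped by methanol, and acidic work-up hydrolyses only the anomeric methoxy group, so C12 is set as S and C11 returns as the lactol; the closest known reaction type is the anodic 1,2-dimethoxylation of simple vinyl ethers in methanol (Shono-type oxidation, Moeller-type enol ether radical-cation trapping), not yet shown on a chiral 2,3-disubstituted dihydropyran or used for stereocontrol.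

**Step 5**
Reactants: 8 (3S,5S,6R)-6-Ar-3-methoxy-5-methyltetrahydro-2H-pyran-2-ol; 9 (Z)-crotylboronic acid pinacol ester
Product: 10 (1R,2S,4S,5R,6S)-1-Ar-4-methoxy-2,6-dimethyloct-7-ene-1,5-diol
Conditions: 9 (1.5 equiv), toluene, 40 °C; aq. NaHCO3 work-up
Reagents that add atoms: none
Why: Thermal allylboration (Hoffmann–Roush type) of the open hydroxy-aldehyde form of the lactol: the chair transition state of the (Z)-crotylboronate gives 10,11-syn and the α-methoxy group steers attack in the Cornforth/polar Felkin–Anh sense to 11,12-anti, so C10 (S) and C11 (R) are set under matched substrate control.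

**Step 6**
Reactants: 10 (1R,2S,4S,5R,6S)-1-Ar-4-methoxy-2,6-dimethyloct-7-ene-1,5-diol; 11 methacrolein
Product: 12 (2E,4S,5R,6S,8S,9R)-9-Ar-5,9-dihydroxy-6-methoxy-2,4,8-trimethylnon-2-enal
Conditions: 11 (10 equiv), Hoveyda–Grubbs II (7 mol %), CH2Cl2, 40 °C
Reagents that add atoms: none
Why: Ru-catalysed olefin cross-metathesis of the terminal alkene with excess methacrolein gives the thermodynamically favoured E-trisubstituted enal (installs C8=C9 and C7), tolerates free hydroxyls and Ar–Br, and is run before silylation to keep the allylic site uncrowded.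

**Step 7**
Reactants: 12 (2E,4S,5R,6S,8S,9R)-9-Ar-5,9-dihydroxy-6-methoxy-2,4,8-trimethylnon-2-enal
Product: 13 (2E,4S,5R,6S,8S,9R)-9-Ar-6-methoxy-2,4,8-trimethyl-5,9-bis[(triethylsilyl)oxy]non-2-enal
Conditions: TESCl, imidazole, DMAP (cat.), DMF, 0 °C to rt
Reagents that add atoms: chlorotriethylsilane CC[Si](Cl)(CC)CC
Why: Silyl chloride/imidazole silylation under non-enolising conditions caps the C11 and C15 hydroxyls so that the C7 hydroxyl made next is the only free alcohol at the carbamoylation stage; no stereocentre is touched.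

**Step 8**
Reactants: 13 (2E,4S,5R,6S,8S,9R)-9-Ar-6-methoxy-2,4,8-trimethyl-5,9-bis[(triethylsilyl)oxy]non-2-enal; 14 allyl methyl ether
Product: 15 (3S,4S,5E,7S,8R,9S,11S,12R)-12-Ar-3,9-dimethoxy-5,7,11-trimethyl-8,12-bis[(triethylsilyl)oxy]dodeca-1,5-dien-4-ol
Conditions: 14, s-BuLi, THF, −78 °C; (+)-Ipc2BOMe; BF3·OEt2; 13, −78 °C; NaBO3·4H2O, THF/H2O
Reagents that add atoms: none
Why: Brown (Z)-γ-methoxyallylboration: 1,2-addition to the enal through a chair transition state gives the 6,7-syn methoxy alcohol and the (−)-α-pinene-derived Ipc ligands direct Re-face attack, which sets 7S and 6S and brings in the C6 methyl ether and the C4=C5 vinyl group.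

**Step 9**
Reactants: 16 2-bromopropanamide (racemic)
Product: 18 2-(triphenyl-λ5-phosphanylidene)propanamide, via phosphonium bromide 17 (not isolated)
Conditions: PPh3, MeCN, 80 °C; then aq. NaOH, CH2Cl2, 0 °C
Reagents that add atoms: triphenylphosphine c1ccc(cc1)P(c1ccccc1)c1ccccc1
Why: SN2 quaternisation of triphenylphosphine by the α-bromo amide followed by deprotonation gives the amide-stabilised Wittig ylide, the racemic centre of 16 becoming the ylide carbon.

**Step 10**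
Reactants: 15 (3S,4S,5E,7S,8R,9S,11S,12R)-12-Ar-3,9-dimethoxy-5,7,11-trimethyl-8,12-bis[(triethylsilyl)oxy]dodeca-1,5-dien-4-ol; 18 2-(triphenyl-λ5-phosphanylidene)propanamide
Product: 20 (2E,6S,7S,8E,10S,11R,12S,14S,15R)-15-Ar-7-hydroxy-6,12-dimethoxy-2,8,10,14-tetramethyl-11,15-bis[(triethylsilyl)oxy]pentadeca-2,8-dienamide, via lactol 19 (not isolated)
Conditions: Rh(acac)(CO)2 (2 mol %), Xantphos, CO/H2 (1:1, 10 bar), toluene, 65 °C; then 18, toluene, 90 °C
Reagents that add atoms: carbon monoxide [C-]#[O+]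
Why: Tandem hydroformylation–Wittig olefination: Rh/Xantphos formylates only the terminal vinyl group at its end carbon (trisubstituted alkene and Ar–Br are inert), the aldehyde is held as δ-lactol 19 by the C7 hydroxyl, and the stabilised α-methyl ylide opens it to the E-2-methyl-2-enamide.

**Step 11**
Reactants: 20 (2E,6S,7S,8E,10S,11R,12S,14S,15R)-15-Ar-7-hydroxy-6,12-dimethoxy-2,8,10,14-tetramethyl-11,15-bis[(triethylsilyl)oxy]pentadeca-2,8-dienamide
Product: 21 19-membered macrolactam (amide N bonded to aryl C20; 7-OH free; 11,15-bis-O-TES; aryl O-TIPS; 6S,7S,10S,11R,12S,14S,15R; 2E,8E)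
Conditions: CuI (50 mol %), MeNHCH2CH2NHMe, K2CO3, toluene (2 mM), 110 °C
Reagents that add atoms: none
Why: Intramolecular Goldberg (Ullmann-type) amidation: the Cu(I)–diamine amidate of the primary amide couples with the aryl bromide at high dilution to close the 19-membered lactam, the more acidic amide N–H being arylated in preference to the neutral C7 alcohol under K2CO3, and no stereocentre is affected.

**Step 12**
Reactants: 21 19-membered macrolactam with free 7-OH
Product: 23 7-O-carbamoyl macrolactam (11,15-bis-O-TES; aryl O-TIPS), via N-trichloroacetyl carbamate 22 (not isolated)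
Conditions: Cl3CC(O)NCO, CH2Cl2, 0 °C; then K2CO3 (cat.), MeOH, 0 °C
Reagents that add atoms: trichloroacetyl isocyanate O=C=NC(=O)C(Cl)(Cl)Cl
Why: Carbamoylation with trichloroacetyl isocyanate (Kočovský method): the C7 allylic alcohol is the only free hydroxyl and adds to the acyl isocyanate with retention at C7, and mild methanolysis removes the trichloroacetyl group to leave the primary carbamate.

**Step 13**
Reactants: 23 7-O-carbamoyl macrolactam (11,15-bis-O-TES; aryl O-TIPS)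
Product: 24 target CNP0309815.1 (6S,7S,10S,11R,12S,14S,15R; 2E,8E)
Conditions: TBAF, AcOH (1:1), THF, 0 °C to rt
Reagents that add atoms: none
Why: Fluoride-mediated desilylation buffered with acetic acid cleaves the aryl TIPS ether and both secondary TES ethers without base damage to the carbamate or enamide, giving the target with all seven stereocentres unchanged.

**Compound list**
1 | 3-bromo-5-hydroxybenzaldehyde | O=Cc1cc(O)cc(Br)c1 | starting material
2 | 3-bromo-5-[(triisopropylsilyl)oxy]benzaldehyde | O=Cc1cc(Br)cc(O[Si](C(C)C)(C(C)C)C(C)C)c1 | intermediate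
3 | cis-2-butene | C/C=C\C | starting material
4 | (1R,2S)-1-Ar-2-methylbut-3-en-1-ol | C=C[C@H](C)[C@@H](O)c1cc(Br)cc(O[Si](C(C)C)(C(C)C)C(C)C)c1 | intermediate
5 | (5S,6R)-6-Ar-5-methyltetrahydro-2H-pyran-2-ol (anomer mixture) | OC1CC[C@H](C)[C@@H](O1)c1cc(Br)cc(O[Si](C(C)C)(C(C)C)C(C)C)c1 | intermediate (not isolated)
6 | (2R,3S)-2-Ar-3-methyl-3,4-dihydro-2H-pyran | C1=CC[C@H](C)[C@@H](O1)c1cc(Br)cc(O[Si](C(C)C)(C(C)C)C(C)C)c1 | intermediate
7 | (3S,5S,6R)-6-Ar-2,3-dimethoxy-5-methyltetrahydro-2H-pyran (anomer mixture) | CO[C@H]1C[C@H](C)[C@@H](OC1OC)c1cc(Br)cc(O[Si](C(C)C)(C(C)C)C(C)C)c1 | intermediate (not isolated)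
8 | (3S,5S,6R)-6-Ar-3-methoxy-5-methyltetrahydro-2H-pyran-2-ol (anomer mixture) | CO[C@H]1C[C@H](C)[C@@H](OC1O)c1cc(Br)cc(O[Si](C(C)C)(C(C)C)C(C)C)c1 | intermediate
9 | (Z)-crotylboronic acid pinacol ester | C/C=C\CB1OC(C)(C)C(C)(C)O1 | starting material
10 | (1R,2S,4S,5R,6S)-1-Ar-4-methoxy-2,6-dimethyloct-7-ene-1,5-diol | C=C[C@H](C)[C@@H](O)[C@@H](OC)C[C@H](C)[C@@H](O)c1cc(Br)cc(O[Si](C(C)C)(C(C)C)C(C)C)c1 | intermediate
11 | methacrolein | CC(=C)C=O | starting material
12 | (2E,4S,5R,6S,8S,9R)-9-Ar-5,9-dihydroxy-6-methoxy-2,4,8-trimethylnon-2-enal | O=C/C(C)=C/[C@H](C)[C@@H](O)[C@@H](OC)C[C@H](C)[C@@H](O)c1cc(Br)cc(O[Si](C(C)C)(C(C)C)C(C)C)c1 | intermediate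
13 | (2E,4S,5R,6S,8S,9R)-9-Ar-6-methoxy-2,4,8-trimethyl-5,9-bis[(triethylsilyl)oxy]non-2-enal | O=C/C(C)=C/[C@H](C)[C@@H](O[Si](CC)(CC)CC)[C@@H](OC)C[C@H](C)[C@@H](O[Si](CC)(CC)CC)c1cc(Br)cc(O[Si](C(C)C)(C(C)C)C(C)C)c1 | intermediate
14 | allyl methyl ether | C=CCOC | starting material
15 | (3S,4S,5E,7S,8R,9S,11S,12R)-12-Ar-3,9-dimethoxy-5,7,11-trimethyl-8,12-bis[(triethylsilyl)oxy]dodeca-1,5-dien-4-ol | C=C[C@H](OC)[C@@H](O)/C(C)=C/[C@H](C)[C@@H](O[Si](CC)(CC)CC)[C@@H](OC)C[C@H](C)[C@@H](O[Si](CC)(CC)CC)c1cc(Br)cc(O[Si](C(C)C)(C(C)C)C(C)C)c1 | intermediate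
16 | 2-bromopropanamide (racemic) | CC(Br)C(N)=O | starting material
17 | (1-amino-1-oxopropan-2-yl)triphenylphosphonium bromide | CC(C(N)=O)[P+](c1ccccc1)(c1ccccc1)c1ccccc1.[Br-] | intermediate (not isolated)
18 | 2-(triphenyl-λ5-phosphanylidene)propanamide | CC(C(N)=O)=P(c1ccccc1)(c1ccccc1)c1ccccc1 | intermediate
19 | (5S,6S)-5-methoxy-6-[(2E,4S,5R,6S,8S,9R)-9-Ar-6-methoxy-4,8-dimethyl-5,9-bis[(triethylsilyl)oxy]non-2-en-2-yl]tetrahydro-2H-pyran-2-ol (anomer mixture) | OC1CC[C@H](OC)[C@@H](O1)/C(C)=C/[C@H](C)[C@@H](O[Si](CC)(CC)CC)[C@@H](OC)C[C@H](C)[C@@H](O[Si](CC)(CC)CC)c1cc(Br)cc(O[Si](C(C)C)(C(C)C)C(C)C)c1 | intermediate (not isolated)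
20 | (2E,6S,7S,8E,10S,11R,12S,14S,15R)-15-Ar-7-hydroxy-6,12-dimethoxy-2,8,10,14-tetramethyl-11,15-bis[(triethylsilyl)oxy]pentadeca-2,8-dienamide | NC(=O)/C(C)=C/CC[C@H](OC)[C@@H](O)/C(C)=C/[C@H](C)[C@@H](O[Si](CC)(CC)CC)[C@@H](OC)C[C@H](C)[C@@H](O[Si](CC)(CC)CC)c1cc(Br)cc(O[Si](C(C)C)(C(C)C)C(C)C)c1 | intermediate
21 | 19-membered macrolactam of 20 (N–C20 bond; 7-OH free; 11,15-bis-O-TES; aryl O-TIPS; 6S,7S,10S,11R,12S,14S,15R; 2E,8E) | CO[C@H]1C[C@H](C)[C@@H](O[Si](CC)(CC)CC)c2cc(O[Si](C(C)C)(C(C)C)C(C)C)cc(c2)NC(=O)/C(C)=C/CC[C@H](OC)[C@@H](O)/C(C)=C/[C@H](C)[C@H]1O[Si](CC)(CC)CC | intermediate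
22 | 21 carrying C7–O–C(=O)NH–C(=O)CCl3 | CO[C@H]1C[C@H](C)[C@@H](O[Si](CC)(CC)CC)c2cc(O[Si](C(C)C)(C(C)C)C(C)C)cc(c2)NC(=O)/C(C)=C/CC[C@H](OC)[C@@H](OC(=O)NC(=O)C(Cl)(Cl)Cl)/C(C)=C/[C@H](C)[C@H]1O[Si](CC)(CC)CC | intermediate (not isolated)
23 | 21 carrying C7–O–C(=O)NH2 (11,15-bis-O-TES, aryl O-TIPS) | CO[C@H]1C[C@H](C)[C@@H](O[Si](CC)(CC)CC)c2cc(O[Si](C(C)C)(C(C)C)C(C)C)cc(c2)NC(=O)/C(C)=C/CC[C@H](OC)[C@@H](OC(N)=O)/C(C)=C/[C@H](C)[C@H]1O[Si](CC)(CC)CC | intermediate
24 | CNP0309815.1 (6S,7S,10S,11R,12S,14S,15R; 2E,8E) | CO[C@H]1C[C@H](C)[C@@H](O)c2cc(O)cc(c2)NC(=O)/C(C)=C/CC[C@H](OC)[C@@H](OC(N)=O)/C(C)=C/[C@H](C)[C@H]1O | target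

**Totals**
Total steps: 13. Longest linear sequence: 12 (steps 1–8 and 10–13; step 9 is a one-step side branch).

**Three steps most likely to fail**

Step 4 (proposed new anodic dimethoxylation). Risks are poor face selectivity at C12, enol-ether dimerisation and over-oxidation. The fallback uses known glycal chemistry and sets out from 6. Epoxidation with dimethyldioxirane (acetone/CH2Cl2, −78 to 0 °C) anti to the C14 methyl, followed by in situ methanolysis of the 1,2-anhydro intermediate, gives (3S,5S,6R)-6-Ar-2-methoxy-5-methyltetrahydro-2H-pyran-3-ol F1. Williamson methylation (NaH, MeI, THF) then gives the dimethoxy acetal 7, where the fallback comes back to the route; the same acid hydrolysis leads to 8.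

Step 6 (cross-metathesis of an allylically branched alkene with methacrolein). The risk is low conversion or homodimerisation. The fallback sets out from 10. Silylation (TESCl, imidazole, DMF) gives (3S,4R,5S,7S,8R)-8-Ar-5-methoxy-3,7-dimethyl-4,8-bis[(triethylsilyl)oxy]oct-1-ene F2. Ozonolysis (O3, CH2Cl2/MeOH, pyridine, −78 °C; PPh3) gives (2R,3R,4S,6S,7R)-7-Ar-4-methoxy-2,6-dimethyl-3,7-bis[(triethylsilyl)oxy]heptanal F3. Wittig olefination with commercial 2-(triphenylphosphoranylidene)propanal (toluene, 80 °C) gives the E-enal 13, where it comes back to the route.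

Step 11 (aryl C–N macrocyclisation with the C7 hydroxyl free). Risks are oligomerisation, O-arylation or oxa-Michael closure. The fallback closes the ring at the acyl C–N bond instead and sets out from 15.
- The same hydroformylation to lactol 19, but olefination with commercial ethyl 2-(triphenylphosphoranylidene)propanoate, gives the ethyl ester analogue of 20, ethyl (2E,6S,7S,8E,10S,11R,12S,14S,15R)-15-Ar-7-hydroxy-6,12-dimethoxy-2,8,10,14-tetramethyl-11,15-bis[(triethylsilyl)oxy]pentadeca-2,8-dienoate F4.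
- Pd-catalysed amination with benzophenone imine (Pd2(dba)3, BINAP, Cs2CO3, toluene, 90 °C) gives the N-(diphenylmethylidene)aniline ester F5.
- Cleavage with NH2OH·HCl/NaOAc in MeOH gives the free aniline ester F6.
- Me3SnOH (1,2-dichloroethane, 80 °C) gives the seco amino acid F7.
- High-dilution macrolactamisation (BOP-Cl, i-Pr2NEt, toluene, 85 °C) gives 21, where it comes back to the route.

**Further compounds**
F1 | step 4 | (3S,5S,6R)-6-Ar-2-methoxy-5-methyltetrahydro-2H-pyran-3-ol | O[C@H]1C[C@H](C)[C@@H](OC1OC)c1cc(Br)cc(O[Si](C(C)C)(C(C)C)C(C)C)c1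
F2 | step 6 | (3S,4R,5S,7S,8R)-8-Ar-5-methoxy-3,7-dimethyl-4,8-bis[(triethylsilyl)oxy]oct-1-ene | C=C[C@H](C)[C@@H](O[Si](CC)(CC)CC)[C@@H](OC)C[C@H](C)[C@@H](O[Si](CC)(CC)CC)c1cc(Br)cc(O[Si](C(C)C)(C(C)C)C(C)C)c1
F3 | step 6 | (2R,3R,4S,6S,7R)-7-Ar-4-methoxy-2,6-dimethyl-3,7-bis[(triethylsilyl)oxy]heptanal | O=C[C@H](C)[C@@H](O[Si](CC)(CC)CC)[C@@H](OC)C[C@H](C)[C@@H](O[Si](CC)(CC)CC)c1cc(Br)cc(O[Si](C(C)C)(C(C)C)C(C)C)c1
F4 | step 11 | ethyl (2E,6S,7S,8E,10S,11R,12S,14S,15R)-15-Ar-7-hydroxy-6,12-dimethoxy-2,8,10,14-tetramethyl-11,15-bis[(triethylsilyl)oxy]pentadeca-2,8-dienoate | CCOC(=O)/C(C)=C/CC[C@H](OC)[C@@H](O)/C(C)=C/[C@H](C)[C@@H](O[Si](CC)(CC)CC)[C@@H](OC)C[C@H](C)[C@@H](O[Si](CC)(CC)CC)c1cc(Br)cc(O[Si](C(C)C)(C(C)C)C(C)C)c1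
F5 | step 11 | F4 with Br replaced by N=CPh2 (N-diphenylmethylidene aniline, not isolated) | CCOC(=O)/C(C)=C/CC[C@H](OC)[C@@H](O)/C(C)=C/[C@H](C)[C@@H](O[Si](CC)(CC)CC)[C@@H](OC)C[C@H](C)[C@@H](O[Si](CC)(CC)CC)c1cc(N=C(c2ccccc2)c2ccccc2)cc(O[Si](C(C)C)(C(C)C)C(C)C)c1
F6 | step 11 | F4 with Br replaced by NH2 (aniline ethyl ester) | CCOC(=O)/C(C)=C/CC[C@H](OC)[C@@H](O)/C(C)=C/[C@H](C)[C@@H](O[Si](CC)(CC)CC)[C@@H](OC)C[C@H](C)[C@@H](O[Si](CC)(CC)CC)c1cc(N)cc(O[Si](C(C)C)(C(C)C)C(C)C)c1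
F7 | step 11 | seco amino acid (free CO2H at C1, NH2 on the arene) | OC(=O)/C(C)=C/CC[C@H](OC)[C@@H](O)/C(C)=C/[C@H](C)[C@@H](O[Si](CC)(CC)CC)[C@@H](OC)C[C@H](C)[C@@H](O[Si](CC)(CC)CC)c1cc(N)cc(O[Si](C(C)C)(C(C)C)C(C)C)c1
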